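Compound numbers are fixed by the steps below and used throughout. Ring A carries the free hydroxyl at A1, the chain at A3 and the ether oxygen at A5. Ring B carries the ether oxygen at B1, hydroxyls at B2 and B4 and the chain at B6.

## Analysis of the target

The target 23 is a 20-membered macrocycle in which two benzene rings are tied together twice: by a diaryl ether oxygen between A5 and B1, and by an unbranched chain of fourteen CH2 groups between A3 and B6. Ring A is a 1,3,5-trisubstituted benzene. Ring B is tetrasubstituted, with oxygen at B1, B2 and B4, the chain at B6 and hydrogen at B3 and B5. There is no stereocentre and no double-bond geometry, so the problem is one of constitution only. The sensitive part is ring B: with its hydroxyls free it is a hydroxyquinol-type ring that oxidises readily to a quinone, so the phenols should stay masked until the last step and the masks must come off without breaking the diaryl ether. Three things make the synthesis hard: closing a 20-membered ring, forming a diaryl ether at B1 whose oxygen sits between the B2 oxygen and the B6 chain, and telling the B1 oxygen apart from those at B2 and B4. The strategy rests on the pattern of ring B. The B1 and B4 oxygens are para, B2 is next to B1, the carbon substituent is at B6, and B3 and B5 are bare. A 4-alkenyl-4-oxy-3-alkoxycyclobutenone unfolds into exactly this pattern on heating: the carbonyl carbon becomes B4, the ring CH becomes B3, the alkoxy carbon B2, the quaternary carbon B1, and the two alkene carbons B6 and B5. Because the oxygen on the quaternary carbon can be silylated beforehand while the B4 oxygen is born as a free phenol, the same step also solves the differentiation problem.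

## Retrosynthetic reasoning

The first cut removes only protecting groups. Target 23 is taken back to the tris-ether 22, with methyl on the A1 and B4 oxygens and isopropyl on the B2 oxygen. Keeping all three phenols capped until the end keeps the oxidisable free ring B out of every earlier step. The forward reaction has to break three alkyl–oxygen bonds with a boron Lewis acid and leave the diaryl ether alone, which it should because that ether offers no alkyl carbon for attack.

Macrocycle 22 is opened at the bond between A3 and the last chain carbon, which leads to the bromo alkene 20. This is the least hindered bond of the large ring: A3 has hydrogen on both neighbours, whereas the ether oxygen at B1 is flanked on both sides. In the forward sense the terminal alkene is hydroborated to the alkylborane 21, which couples with the aryl bromide under palladium catalysis. Cutting here means the crowded ether is made intermolecularly, where an excess of one partner can be used, and the ring closure only has to beat oligomerisation.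

The diaryl ether of 20 is cut at the A5–O bond. Ring B then enters as phenol 18 and ring A as the boronic acid 19, which already holds methoxy, bromine and boron in the 1,3,5 relationship. Cutting on the ring A side avoids any need for a leaving group on the electron-rich and crowded B1 carbon. The forward reaction is a copper-mediated oxidative coupling at room temperature that must leave the aryl bromide and the alkene untouched.

Phenol 18 is traced to 16 through 17 by exchanging the roles of the two para oxygens: the free B4 hydroxyl of 16 is methylated to give 17, and the silyl group on the B1 oxygen is then removed. No skeletal bond is made here; these two steps use the differentiation created in the key step.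

Ring B of 16 is then disconnected at B4–B5. Phenol 16 is the tautomer of cyclohexadienone 15, which is the 6π closure product of dienylketene 14, and 14 is the ring-opened form of cyclobutenone 13. This is the place to cut because it converts a tetrasubstituted arene with three differently marked oxygens into a four-membered ring whose substituents are attached one at a time, with no regiochemical choice left for the arene-forming step. One thermal step without reagent should deliver ring B, the B4–B5 bond and the B1/B4 differentiation together.

Cyclobutenone 13 is the silyl ether of alcohol 12, and 12 is cut at the bond between the quaternary carbon (future B1) and the alkenyl carbon (future B6). The forward reaction is the addition of alkenyllithium 11, made from bromide 10, to dione 3. It has to occur at the carbonyl next to the isopropoxy-bearing carbon, the only carbonyl of 3 that is not deactivated as a vinylogous ester.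

Dione 3 has hydrogen on the ring carbon that becomes B3, so one alkoxy group of squarate 1 must be replaced by hydrogen. Hydride addition to 1 gives 2, and acid-induced transposition of oxygen in 2 gives 3.

Bromodiene 10 is cut at its allylic C3–C4 bond into Grignard reagent 9 and the allylic bromide 8. Reagent 9 comes from bromide 7, which is cut three carbons from its bromine into Grignard reagent 6 (from 4) and dibromide 5. The carbon count 10 + 3 + 3 puts the 2-bromoalkene and the terminal alkene at opposite ends of a sixteen-carbon chain in two steps, and neither step needs a selective reaction of an alkyne next to an alkene.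

## Alternatives that were turned down

Alternative 1: The macrocycle is disconnected between the first and second chain carbons next to ring A, with a sulfur atom inserted there. The ring would first be closed as a thioether, oxidised to the 21-membered sulfone A2, and A2 would be contracted by a Ramberg–Bäcklund reaction (α-halogenation at the benzylic carbon under base, 1,3-elimination, extrusion of the sulfur bridge) to the macrocyclic alkene A1. Hydrogenation of A1 and cleavage of its three methyl ethers would give 23. In its favour, carbon–sulfur bond formation is among the most forgiving macrocyclisations, the contraction is tolerant, and the alkene geometry does not matter. Against it, the plan addresses only the large ring. Ring B with its three oxygens and the hindered ether at B1 must come from other chemistry, and the single carbon–carbon bond costs a benzylic halide, a chain thiol, an oxidation, the contraction and a hydrogenation. On reliability of the ring closure itself this alternative is probably stronger than the coupling of 20 to 22. The chosen route offers a constructive answer for ring B and its oxygen differentiation, and a one-flask ring closure.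

Alternative 2: Both benzene rings are opened by retro-aldol logic to the acyclic hexaoxo diester A4. Base would fold each triketo ester terminus by intramolecular aldol condensation and aromatisation, giving the bis-resorcylate A3 with both rings formed in one operation. In its favour, it is biomimetic, starts from a symmetric achiral chain, and forms more skeletal bonds per step than the chosen route, which builds only one ring. Against it, A3 is twofold symmetric while the two rings of 23 differ. In A3 the B1 carbon carries an ester carbon where 23 needs oxygen, and ring A carries an ester it does not need. The sequence would therefore have to desymmetrise A3, degrade one ester to an oxygen substituent, remove the other, and then form the crowded diaryl ether as the macrocyclisation. A4 also has many competing enolisation and cyclisation modes. Compared with the chosen strategy it leaves open exactly the two points that the cyclobutenone route settles, the oxygen at B1 and its differentiation from B2 and B4. The price paid in the chosen route is that ring A is bought ready-made as 19.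

Alternative 3: Ring A and the macrocycle are disconnected together, back to the diazo enone A6, in which ring B carries an ethynyl ether on its B1 oxygen. Irradiation would trigger a Wolff rearrangement to a vinylketene, which adds across the tethered alkyne; the resulting strained vinylcyclobutenone opens and recloses to the phenol A5. Four bonds, ring A and the 20-membered ring would form at once, and the A1 hydroxyl would emerge free. On convergence this is stronger than the chosen route, which needs a separate macrocyclisation. Against it, the ketene–alkyne cycloaddition must span a 20-membered ring. At the dilution this requires, a short-lived ketene is more likely to be lost to dimerisation or to stray nucleophiles. The ethynyl ether on a doubly ortho-substituted phenol is hard to make and labile, and ring B with a marked B1 oxygen must still come from elsewhere. The chosen strategy uses the same kind of pericyclic cascade in a setting where the reacting alkene is held next to the ketene (13 to 16), and closes the large ring by a separate step that can be tuned on its own.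

Key step: step 6

Remark: 23 has no stereocentre; the stereocentres in 2, 12 and 13 are racemic and vanish in the following step. Compounds 1, 4, 5, 8 and 19 are taken as purchasable.

## Route

Step 1
Reactants: 1 diisopropyl squarate (3,4-diisopropoxycyclobut-3-ene-1,2-dione)
Product: 3 3-isopropoxycyclobut-3-ene-1,2-dione, via hydroxycyclobutenone 2 (not isolated)
Conditions: LiAlH(OtBu)3, THF, −78 → −20 °C; aq. work-up; then conc. HCl (cat.), CH2Cl2, rt
Reagents that add atoms: none
Why: The bulky alkoxyaluminium hydride adds once to a squarate carbonyl (1,2-reduction) to give racemic 2; acid then ionises the allylic carbinol, the oxygen is transposed to the far alkoxy carbon and isopropanol is lost, the standard conversion of squarate 1,2-adducts into 3-alkoxycyclobutenediones.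

Step 2
Reactants: 4 10-bromodec-1-ene; 5 1,3-dibromopropane
Product: 7 13-bromotridec-1-ene, via dec-9-enylmagnesium bromide 6 (not isolated)
Conditions: Mg, THF, 40 °C; then 5 (3 equiv), Li2CuCl4 (2 mol%), THF, −10 °C → rt
Reagents that add atoms: none
Why: Grignard formation followed by Li2CuCl4-catalysed sp3–sp3 cross-coupling with a primary alkyl bromide; the excess of 5 should hold the coupling at one end, and surplus 5 is removed by distillation.

Step 3
Reactants: 7 13-bromotridec-1-ene; 8 2,3-dibromoprop-1-ene
Product: 10 2-bromohexadeca-1,15-diene, via tridec-12-enylmagnesium bromide 9 (not isolated)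
Conditions: Mg, THF, 40 °C; then 8, CuI (5 mol%), THF, −20 °C → rt
Reagents that add atoms: none
Why: Copper-catalysed allylic substitution of a Grignard reagent on the allylic C–Br bond of 8; SN2 and SN2′ attack lead to the same 2-bromoalkene, and the vinylic bromide is inert under these conditions.

Step 4
Reactants: 10 2-bromohexadeca-1,15-diene; 3 3-isopropoxycyclobut-3-ene-1,2-dione
Product: 12 (±)-4-(hexadeca-1,15-dien-2-yl)-4-hydroxy-3-isopropoxycyclobut-2-en-1-one, via hexadeca-1,15-dien-2-yllithium 11 (not isolated)
Conditions: t-BuLi (2.0 equiv), Et2O, −78 °C; then cannulated into 3, THF, −78 °C; aq. NH4Cl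
Reagents that add atoms: none
Why: Bromine–lithium exchange (the second equivalent of t-BuLi destroys the tert-butyl bromide formed) gives the alkenyllithium, which undergoes 1,2-addition at the ketone carbonyl next to the isopropoxy carbon and not at the less electrophilic vinylogous ester carbonyl. The new quaternary centre forms without control (racemic) and is erased in step 6.

Step 5
Reactants: 12 (±)-4-(hexadeca-1,15-dien-2-yl)-4-hydroxy-3-isopropoxycyclobut-2-en-1-one
Product: 13 (±)-4-(tert-butyldimethylsilyloxy)-4-(hexadeca-1,15-dien-2-yl)-3-isopropoxycyclobut-2-en-1-one
Conditions: TBSOTf, 2,6-lutidine, CH2Cl2, −78 → 0 °C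
Reagents that add atoms: tert-butyldimethylsilyl trifluoromethanesulfonate, CC(C)(C)[Si](C)(C)OS(=O)(=O)C(F)(F)F
Why: Silylation of a tertiary alcohol with a silyl triflate and a hindered pyridine base; the low temperature and non-nucleophilic base should spare the strained ring and its vinylogous ester.

Step 6
Reactants: 13 (±)-4-(tert-butyldimethylsilyloxy)-4-(hexadeca-1,15-dien-2-yl)-3-isopropoxycyclobut-2-en-1-one
Product: 16 4-(tert-butyldimethylsilyloxy)-3-isopropoxy-5-(tetradec-13-en-1-yl)phenol, via dienylketene 14 (not isolated), via cyclohexadienone 15 (not isolated)
Conditions: degassed PhMe (0.02 M), 110 °C, Ar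
Reagents that add atoms: none
Why: Heating cleaves the bond between the carbonyl carbon and the quaternary carbon of 13 by thermal conrotatory 4π electrocyclic opening, giving dienylketene 14. The ketene carbon, the central enol ether double bond and the 1,1-disubstituted alkene form a hexatriene, and thermal disrotatory 6π electrocyclisation joins the ketene carbon to the terminal CH2 (bond B4–B5), closing ring B as a six-membered carbocycle in cyclohexa-2,4-dienone 15. Enolisation of 15 then gives phenol 16, and the gain of aromaticity makes the sequence irreversible. The closest known reaction type is the thermal rearrangement of squarate-derived 4-alkenyl- and 4-aryl-4-hydroxy- or 4-silyloxycyclobutenones to hydroquinones and their monoethers. No stereocentre is formed, and the racemic quaternary centre of 13 becomes the sp2 carbon B1. The step needs torquoselectivity: the silyloxy donor on the quaternary carbon should rotate outward, which turns the alkenyl group inward and places it cis to the ketene so that closure can occur. The positional outcome is fixed by the constitution of 13 alone (carbonyl carbon to B4 with free OH, ring CH to B3, isopropoxy carbon to B2, silyloxy carbon to B1, alkene carbons to B6 and B5). The silyl group has no adjacent hydroxyl to migrate to, and the remote terminal alkene is a spectator.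

Step 7
Reactants: 16 4-(tert-butyldimethylsilyloxy)-3-isopropoxy-5-(tetradec-13-en-1-yl)phenol
Product: 17 tert-butyl[2-isopropoxy-4-methoxy-6-(tetradec-13-en-1-yl)phenoxy]dimethylsilane
Conditions: MeI, K2CO3, acetone, rt → 40 °C
Reagents that add atoms: iodomethane, CI
Why: Williamson methylation of the only free phenol (B4); the silyl ether is para to it, so it cannot migrate intramolecularly, and it is shielded by two ortho substituents.

Step 8
Reactants: 17 tert-butyl[2-isopropoxy-4-methoxy-6-(tetradec-13-en-1-yl)phenoxy]dimethylsilane
Product: 18 2-isopropoxy-4-methoxy-6-(tetradec-13-en-1-yl)phenol
Conditions: TBAF, AcOH, THF, 0 °C → rt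
Reagents that add atoms: none
Why: Fluoride cleavage of an aryl silyl ether; the AcOH buffer keeps the electron-rich phenoxide from air oxidation, and the alkyl ethers and the alkene are inert.

Step 9
Reactants: 18 2-isopropoxy-4-methoxy-6-(tetradec-13-en-1-yl)phenol; 19 (3-bromo-5-methoxyphenyl)boronic acid
Product: 20 1-bromo-3-[2-isopropoxy-4-methoxy-6-(tetradec-13-en-1-yl)phenoxy]-5-methoxybenzene
Conditions: Cu(OAc)2, pyridine, 4 Å MS, CH2Cl2, air, rt
Reagents that add atoms: none
Why: Chan–Lam oxidative C–O coupling: the aryl group passes from boron to divalent copper, oxidation gives a trivalent copper aryl phenoxide, reductive elimination forms the A5–O bond, and air reoxidises the copper. The reaction is known to accept doubly ortho-substituted phenols and should leave the aryl bromide and the alkene untouched at room temperature.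

Step 10
Reactants: 20 1-bromo-3-[2-isopropoxy-4-methoxy-6-(tetradec-13-en-1-yl)phenoxy]-5-methoxybenzene
Product: 22 A1,B4-di-O-methyl-B2-O-isopropyl ether of the target (20-membered ring: OMe at A1 and B4, OiPr at B2, ether O between A5 and B1, (CH2)14 from B6 to A3), via alkylborane 21 (not isolated)
Conditions: 9-BBN, THF, rt; then syringe-pump addition to PdCl2(dppf) (15 mol%), AsPh3, Cs2CO3, DMF–THF–H2O, 60 °C, final ca. 2 mM
Reagents that add atoms: none
Why: Anti-Markovnikov hydroboration of the terminal alkene, then intramolecular B-alkyl Suzuki–Miyaura coupling (oxidative addition of zerovalent palladium into the aryl bromide, base-assisted transmetalation of the primary alkyl group, reductive elimination). Slow addition at high dilution should favour closure of the 20-membered ring over oligomerisation, and the wide-bite-angle dppf ligand disfavours β-hydride elimination.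

Step 11
Reactants: 22 A1,B4-di-O-methyl-B2-O-isopropyl ether of the target
Product: 23 target CNP0173380.0 (20-membered ring: OH at A1, B2 and B4, ether O between A5 and B1, (CH2)14 from B6 to A3)
Conditions: BBr3 (excess), CH2Cl2, −78 °C → rt; then H2O
Reagents that add atoms: none
Why: Lewis-acid cleavage of alkyl aryl ethers: BBr3 coordinates each ether oxygen and bromide removes the two methyl groups and the isopropyl group. The diaryl ether has no alkyl C–O bond and should survive.

## Compound list

1 | diisopropyl squarate (3,4-diisopropoxycyclobut-3-ene-1,2-dione) | CC(C)OC1=C(OC(C)C)C(=O)C1=O | starting material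
2 | (±)-4-hydroxy-2,3-diisopropoxycyclobut-2-en-1-one | CC(C)OC1=C(OC(C)C)C(O)C1=O | intermediate (not isolated)
3 | 3-isopropoxycyclobut-3-ene-1,2-dione | CC(C)OC1=CC(=O)C1=O | intermediate
4 | 10-bromodec-1-ene | C=CCCCCCCCCBr | starting material
5 | 1,3-dibromopropane | BrCCCBr | starting material
6 | dec-9-enylmagnesium bromide | C=CCCCCCCCC[Mg]Br | intermediate (not isolated)
7 | 13-bromotridec-1-ene | C=CCCCCCCCCCCCBr | intermediate
8 | 2,3-dibromoprop-1-ene | C=C(Br)CBr | starting material
9 | tridec-12-enylmagnesium bromide | C=CCCCCCCCCCCC[Mg]Br | intermediate (not isolated)
10 | 2-bromohexadeca-1,15-diene | C=C(Br)CCCCCCCCCCCCC=C | intermediate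
11 | hexadeca-1,15-dien-2-yllithium | [Li]C(=C)CCCCCCCCCCCCC=C | intermediate (not isolated)
12 | (±)-4-(hexadeca-1,15-dien-2-yl)-4-hydroxy-3-isopropoxycyclobut-2-en-1-one | C=C(CCCCCCCCCCCCC=C)C1(O)C(OC(C)C)=CC1=O | intermediate
13 | (±)-4-(tert-butyldimethylsilyloxy)-4-(hexadeca-1,15-dien-2-yl)-3-isopropoxycyclobut-2-en-1-one | C=C(CCCCCCCCCCCCC=C)C1(O[Si](C)(C)C(C)(C)C)C(OC(C)C)=CC1=O | intermediate
14 | (3Z)-4-(tert-butyldimethylsilyloxy)-3-isopropoxy-5-methylidenenonadeca-1,3,18-trien-1-one (dienylketene) | O=C=C/C(OC(C)C)=C(O[Si](C)(C)C(C)(C)C)\C(=C)CCCCCCCCCCCCC=C | intermediate (not isolated)
15 | 4-(tert-butyldimethylsilyloxy)-3-isopropoxy-5-(tetradec-13-en-1-yl)cyclohexa-2,4-dien-1-one | O=C1C=C(OC(C)C)C(O[Si](C)(C)C(C)(C)C)=C(CCCCCCCCCCCCC=C)C1 | intermediate (not isolated)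
16 | 4-(tert-butyldimethylsilyloxy)-3-isopropoxy-5-(tetradec-13-en-1-yl)phenol | CC(C)Oc1cc(O)cc(CCCCCCCCCCCCC=C)c1O[Si](C)(C)C(C)(C)C | intermediate
17 | tert-butyl[2-isopropoxy-4-methoxy-6-(tetradec-13-en-1-yl)phenoxy]dimethylsilane | COc1cc(OC(C)C)c(O[Si](C)(C)C(C)(C)C)c(CCCCCCCCCCCCC=C)c1 | intermediate
18 | 2-isopropoxy-4-methoxy-6-(tetradec-13-en-1-yl)phenol | COc1cc(OC(C)C)c(O)c(CCCCCCCCCCCCC=C)c1 | intermediate
19 | (3-bromo-5-methoxyphenyl)boronic acid | COc1cc(Br)cc(B(O)O)c1 | starting material
20 | 1-bromo-3-[2-isopropoxy-4-methoxy-6-(tetradec-13-en-1-yl)phenoxy]-5-methoxybenzene | COc1cc(OC(C)C)c(Oc2cc(Br)cc(OC)c2)c(CCCCCCCCCCCCC=C)c1 | intermediate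
21 | 9-{14-[2-(3-bromo-5-methoxyphenoxy)-3-isopropoxy-5-methoxyphenyl]tetradecyl}-9-borabicyclo[3.3.1]nonane | COc1cc(OC(C)C)c(Oc2cc(Br)cc(OC)c2)c(CCCCCCCCCCCCCCB2C3CCCC2CCC3)c1 | intermediate (not isolated)
22 | A1,B4-di-O-methyl-B2-O-isopropyl ether of the target (macrocycle with OMe at A1 and B4, OiPr at B2) | COc1cc2cc(c1)Oc1c(OC(C)C)cc(OC)cc1CCCCCCCCCCCCCC2 | intermediate
23 | CNP0173380.0 (macrocycle with OH at A1, B2 and B4; ether O between A5 and B1; (CH2)14 from B6 to A3) | Oc1cc2cc(c1)Oc1c(O)cc(O)cc1CCCCCCCCCCCCCC2 | target

## Step count and least certain steps

Total steps: 11. Longest linear sequence: 10 steps (4 → 7 → 10 → 12 → 13 → 16 → 17 → 18 → 20 → 22 → 23); step 1 is a one-step side branch that supplies 3.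

**Step 6 (key step).** The pericyclic cascade is well founded, so the likely failure is intermolecular. Ketene 14 may be captured by the free phenol of 16 already formed, or by traces of water, before it closes. At 110 °C the silyl group may also be passed between phenolic oxygens, which would blur the B1/B4 label. The fallback drops the silyl label and differentiates by sterics after the ring expansion. It sets out from 12, which is heated without protection (PhMe, 110 °C, argon) to give the hydroquinone 2-isopropoxy-6-(tetradec-13-en-1-yl)benzene-1,4-diol F1. The B4 hydroxyl of F1 has hydrogen on both sides, whereas the B1 hydroxyl lies between the isopropoxy group and the chain. One equivalent of MeI with K2CO3 in acetone should therefore methylate B4 preferentially, and the route is rejoined at 18.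

**Step 10.** Closing a 20-membered ring by B-alkyl coupling is the least secure bond formation. At high dilution the transmetalation of the tethered alkylborane is slow, so intermolecular coupling to oligomers, protodeboronation and reduction of the aryl bromide can take over. The fallback closes the ring by olefin metathesis and sets out from 20. Coupling of its aryl bromide with potassium vinyltrifluoroborate (PdCl2(dppf), Cs2CO3, THF–H2O) should give the styrene 1-ethenyl-3-[2-isopropoxy-4-methoxy-6-(tetradec-13-en-1-yl)phenoxy]-5-methoxybenzene F2. Ring-closing metathesis with the second-generation Grubbs catalyst at high dilution should give the macrocyclic alkene with A3–CH=CH in the 20-membered ring, F3, as a mixture of geometric isomers. Hydrogenation over Pd on carbon returns to the route at 22.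

**Step 9.** The B1 hydroxyl is flanked twice and sits on an electron-rich ring. Slow transfer to copper would leave time for oxidative degradation of the phenol and for protodeboronation or homocoupling of 19. The fallback replaces the copper coupling by a metal-free aryl transfer from trivalent iodine and sets out from 18. Commercial 1-bromo-3-iodo-5-methoxybenzene is oxidised with mCPBA and TsOH and treated with 1,3,5-trimethoxybenzene to give (3-bromo-5-methoxyphenyl)(2,4,6-trimethoxyphenyl)iodonium 4-methylbenzenesulfonate F4. With K2CO3 in MeCN this should arylate 18 on oxygen, the trimethoxyphenyl group staying on iodine, and the route is rejoined at 20.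

**Step 4.** Dione 3 has no substituent on its free ring carbon, and the alkenyllithium is strongly basic. Proton transfer, addition–elimination at the isopropoxy-bearing carbon, or attack by residual t-BuLi could compete with the wanted 1,2-addition. The fallback changes the organometallic and avoids t-BuLi altogether, setting out from 10. Magnesium in THF should give hexadeca-1,15-dien-2-ylmagnesium bromide F5, and anhydrous CeCl3 at −78 °C should convert it into dichloro(hexadeca-1,15-dien-2-yl)cerium F6. This weakly basic, oxophilic reagent of trivalent cerium should add cleanly to the ketone carbonyl of 3, and the route is rejoined at 12.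

## Further compounds

F1 | step 6 | 2-isopropoxy-6-(tetradec-13-en-1-yl)benzene-1,4-diol | CC(C)Oc1cc(O)cc(CCCCCCCCCCCCC=C)c1O
F2 | step 10 | 1-ethenyl-3-[2-isopropoxy-4-methoxy-6-(tetradec-13-en-1-yl)phenoxy]-5-methoxybenzene | COc1cc(OC(C)C)c(Oc2cc(C=C)cc(OC)c2)c(CCCCCCCCCCCCC=C)c1
F3 | step 10 | macrocyclic alkene with A3–CH=CH in the 20-membered ring, OMe at A1 and B4, OiPr at B2 (mixture of E and Z, no geometry drawn) | COc1cc2cc(c1)Oc1c(OC(C)C)cc(OC)cc1CCCCCCCCCCCCC=C2
F4 | step 9 | (3-bromo-5-methoxyphenyl)(2,4,6-trimethoxyphenyl)iodonium 4-methylbenzenesulfonate | COc1cc(Br)cc([I+]c2c(OC)cc(OC)cc2OC)c1.Cc1ccc(cc1)S(=O)(=O)[O-]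
F5 | step 4 | hexadeca-1,15-dien-2-ylmagnesium bromide | C=C(CCCCCCCCCCCCC=C)[Mg]Br
F6 | step 4 | dichloro(hexadeca-1,15-dien-2-yl)cerium | C=C(CCCCCCCCCCCCC=C)[Ce](Cl)Cl
A1 | alternative 1 | tri-O-methyl-1',2'-didehydrorobustol (E isomer drawn, either isomer serves) | COc1cc(/C=C/CCCCCCCCCCCCc2cc(OC)cc(OC)c2O3)cc3c1
A2 | alternative 1 | 21-membered cyclic sulfone with SO2 between the first and second chain carbons next to ring A, OMe at A1, B2 and B4 | COc1cc2cc(c1)Oc1c(OC)cc(OC)cc1CCCCCCCCCCCCCS(=O)(=O)C2
A3 | alternative 2 | dimethyl 6,6'-(tetradecane-1,14-diyl)bis(2,4-dihydroxybenzoate) | COC(=O)c1c(O)cc(O)cc1CCCCCCCCCCCCCCc1cc(O)cc(O)c1C(=O)OC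
A4 | alternative 2 | dimethyl 3,5,7,22,24,26-hexaoxooctacosanedioate | COC(=O)CC(=O)CC(=O)CC(=O)CCCCCCCCCCCCCCC(=O)CC(=O)CC(=O)CC(=O)OC
A5 | alternative 3 | robustol B2,B4-dimethyl ether | Oc1cc2cc(c1)Oc1c(OC)cc(OC)cc1CCCCCCCCCCCCCC2
A6 | alternative 3 | 1-diazo-17-[2-(ethynyloxy)-3,5-dimethoxyphenyl]-3-methylideneheptadecan-2-one | [N-]=[N+]=CC(=O)C(=C)CCCCCCCCCCCCCCc1cc(OC)cc(OC)c1OC#C
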